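(The data were generated by integration for an exercise; noise was put on by code.)

Count the target as a share of the charge, not as a concentration.

| flask | starting material | catalyst | remark | time |
|---|---|---|---|---|
| south-east | 25 mM | 0.31 mM | run made earlier |  |
| south | 25 mM | 0.23 mM | run made earlier |  |
| eta | 25 mM | 0.46 mM |  | 25 h |
| theta | 50 mM | 0.46 mM |  | 25 h |
| gamma | 100 mM | 0.46 mM |  | 25 h |
| alpha | 200 mM | 0.46 mM |  | 25 h |

| run | time / h | target / % |
|---|---|---|
| south-east | 1.33 | 18.7 |
| south-east | 2.50 | 10.7 |
| south-east | 4.00 | 8.3 |
| south-east | 8.00 | 5.8 |
| south-east | 15.0 | 5.5 |
| south | 3.00 | 12.0 |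
| south | 6.00 | 8.0 |
| south | 10.0 | 7.0 |
| south | 12.0 | 7.7 |
| south | 15.0 | 6.4 |

(readings scatter by 1 percentage point)

- "hardly changes" means that all values lie within two and a half points (for a concentration: within two and a half percent of the largest)

- [target] at the end for eta, theta, gamma, alpha, in this order
- the course of these numbers from the first flask to the last (hardly changes / rises all the way / falls, then rises / falls all the way / rises, then falls)

- I set both earlier runs against catalyst times time, and they fell on one curve: south read 8.0% at 4.97 M·s, and south-east read 8.3% at 4.46 M·s.
- The curve began high and falling, with south-east reading 18.7% at 1.48 M·s.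
- In the south-east readings, its first fall was ten times as steep as its fall after 4.46 M·s, so I put the knee there.
- From 8.28 M·s on the curve ran into a level, and 5 readings from the two runs averaged 6.48%, give or take 0.45 percentage points.
- I named this the plateau share, the part of the charge standing as target once its gain and its loss balance.
- I read the fall as a passage from kinetic to thermodynamic control.
- I reckoned the plateau share by dividing one rate by another. I took the gain and the loss of target each as catalyst times a material, so catalyst and time cancelled.
- The charge cancels too if each step is first order in material. That was my assumption, since both runs held 25 mM.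
- Eta carried 41.4 M·s of catalyst times time, more than the last south-east reading's 16.7 M·s, and theta, gamma and alpha were set the same. So I placed them on the level.
- My row was 1.62 mM, 3.24 mM, 6.48 mM and 13.0 mM, rising with the charge.
- The forecast differed from my reckoning. It gave 1.5 mM, 1.5 mM, 1.5 mM and 1.5 mM, a course that hardly changes, on the ground of a “fixed critical concentration, independent of charge”.
- The flasks gave 1.63 mM, 3.26 mM, 6.52 mM and 13.0 mM: the course rises all the way.

    target + catalyst ⇌ isomer of the product A + catalyst, rate k1*[catalyst]*[target] forward; the back reaction follows from the equilibrium constant (K = 13.0, k = 7.60 M⁻¹ h⁻¹)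
    target ⇌ isomer of the product B (K = 3.20, k = 0.00920 h⁻¹)
    isomer of the product A + catalyst ⇌ starting material + catalyst, rate k3*[catalyst]*[isomer of the product A] forward; the back reaction follows from the equilibrium constant (k = 490 M⁻¹ h⁻¹)
    starting material + catalyst ⇌ target + catalyst, rate k4*[starting material]*[catalyst] forward; the back reaction follows from the equilibrium constant (K = 1.00, k = 4900 M⁻¹ h⁻¹)

- Isomer of the product A stood at 85.3% of the charge in eta and 85.3% of the charge in alpha. For gamma, the plateau share of 6.48% taken of 100 mM came to 6.48 mM, and gamma stood at 6.52 mM.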